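5 questions lay before the meeting: which flask ends with the most Wu, and how much Wu each flask holds at the end.

    Ej ⇌ Wu (K1 = 5.8, k1 = 1.1 /h, Ea1 = 109 kJ/mol, ΔH1 = 7.00 kJ/mol)
    Wu ⇌ Ul (K2 = 0.46, k2 = 0.015 /h, Ea2 = 119 kJ/mol, ΔH2 = −30.0 kJ/mol)
    Ul ⇌ Zu (K3 = 1.6, k3 = 0.23 /h, Ea3 = 109 kJ/mol, ΔH3 = 13.0 kJ/mol)
    Zu ⇌ Ej (k4 = 0.013 /h, Ea4 = 127 kJ/mol)
    Dw ⇌ Ej, rate k5*(cs5 - [Ej]) while solid is left; crystals form when [Ej] > cs5 (cs5 = 0.25 M, k5 = 0.055 /h)
    Ej ⇌ Wa (K6 = 24, k6 = 0.41 /h, Ea6 = 97.0 kJ/mol, ΔH6 = −22.0 kJ/mol)
    (constants at 60 °C)

| flask | Dw | time | remark | temperature |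
|---|---|---|---|---|
| Thursday's | 0.34 M | 5.0 d | at 20 °C until 4.0 d, from then on at 60 °C |  |
| Wednesday's | 0.34 M | 5.0 d |  | 60 °C |
| Friday's | 0.34 M | 5.0 d |  | 20 °C |
| Saturday's | 0.34 M | 5.0 d |  | 40 °C |

- the flask with the highest amount of Wu, in percent of the Dw charged ("all alike" if they lie within 1.5 percentage points) (Thursday's / Wednesday's / Friday's / Saturday's / all alike)
- final Wu, as a percentage of the Dw charged, in Thursday's
- final Wu, as a percentage of the Dw charged, in Wednesday's
- final Wu, as a percentage of the Dw charged, in Friday's
- final Wu, as a percentage of the Dw charged, in Saturday's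

- Dw is a solid; its amount is given per volume of the solution
- at 60 °C the constants are as listed, elsewhere as the activation energies and enthalpies make them
- at the start none of Dw is in solution
- what has only dissolved of Dw counts as not reacted

Minutes. I put forward one quantity to carry: the split at 20 °C, 1.49, the forward constant of Ej to Wu over the forward constant of Ej to Wa at the flask's temperature. It counts the Wu made per Wa formed from Ej (the selectivity factor), and 1 is the zero of its scale, the even case. At 40 °C I made it 2.03 and at 60 °C 2.68, so it rises with temperature.

I argued that the split needs two companions. One is the lag: the solid takes at least 1.03 d to dissolve. The other is the half-life of Ej against its two forward steps, 3.37 d at 20 °C and 0.217 d at 40 °C.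

Friday's Ej has a half-life longer than the lag, so I let it decay from the end of the lag and gave Wu the split's share of what reacted. That made 33.4% for Friday's.

Saturday's Ej has a half-life shorter than the lag, so I split the whole charge at once. But Wu there leaks, back to Ej, of which Wa takes its share by the split, and onward to Ul. I put the half-life of that leak at 4.18 d, which made 34.7% for Saturday's.

At 60 °C the same leak has a half-life of 0.434 d, shorter than the 5.0 d allowed, so for Wednesday's I took the equilibrium of the loop: 15.4%.

Thursday's I treated as Friday's up to 4.0 d, with 45.7% reacted. The rest then split at the hot value, and the excess over Wednesday's equilibrium leaked for the last day, which made 25.8%. My order put Saturday's first.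

The forecaster, who had seen the problem and nothing else, answered Saturday's, with 27% in Thursday's, 15.5% in Wednesday's, 30% in Friday's and 38% in Saturday's, holding that at the middle temperature “Wu forms faster than Wa and is only slowly drained”. These figures are the forecaster's, not mine: for Saturday's the forecast stood above my figure, and for Friday's below it.

Saturday's, the flask both lists named, ends highest, with 33.6%, against 30.1% in Friday's, 22.0% in Thursday's and 15.4% in Wednesday's. Saturday's Wu had read 47.3% at 2.50 d, so that flask ended on the falling side. Dividing Friday's Wu at 2.50 d by the split gives 9.48% of Wa, and the reading there is 9.77%. In the neighbour flask, Thursday's left until 30 h, the same division gives 3.59%, and the reading is 3.64%.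

(All constants were set for the occasion; the flask was simulated.)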